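**Strategy.** The carbocycle is closed by joining the carbinol carbon C2 to C1, the future quaternary epoxide carbon of the 7-oxabicyclo[4.1.0]hept-3-ene core. C2 is an allylic alcohol next to an epoxide carbon, so the C1–C6 epoxide is read as a (Z)-alkene and C2 as an aldehyde: an intramolecular Nozaki–Hiyama–Kishi reaction of an acyclic (Z)-iodoalkene enal forms the ring and the C2 stereocentre in one operation. The precursor carries a single stereocentre, the C5 silyl ether from a Corey–Bakshi–Shibata reduction; it steers the ring closure to the 1,4-trans dienol and later, as the free alcohol, delivers the epoxide oxygen to its own face.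

Key step: step 13

Remark: locants follow the target name (C1 bears the butenoic acid chain, C2 and C5 the secondary hydroxyls, C3 the heptenyl group, C4 the hydroxymethyl group, C6 is the epoxide CH); 2-(trimethylsilyl)ethyl methacrylate is assumed not to be stocked and is made in step 10.

Step 1
Reactants: 1 hept-1-yne
Product: 3 (E)-1-iodohept-1-ene, via (E)-hept-1-enylzirconocene chloride 2 (not isolated)
Conditions: Cp2Zr(H)Cl, THF, rt; then I2, 0 °C
Reagents that add atoms: iodine, II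
Why: Hydrozirconation adds Zr–H syn with zirconium at the terminal carbon and iodinolysis of the C–Zr bond goes with retention, so only the (E)-iodoalkene should form.

Step 2
Reactants: 3 (E)-1-iodohept-1-ene; 4 but-2-yne-1,4-diol
Product: 7 4-[(E)-hept-1-en-1-yl]-3-(hydroxymethyl)furan-2(5H)-one, via (E)-hept-1-enylmagnesium chloride 5 (not isolated), via alkenylmagnesium chelate 6 (not isolated)
Conditions: 3, i-PrMgCl·LiCl, THF, rt; 4, i-PrMgCl (2 equiv), THF; combine, CuI (10 mol %), THF–PhMe, 70 °C; CO2, 0 °C; 2 M HCl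
Reagents that add atoms: carbon dioxide, O=C=O
Why: Hydroxyl-directed anti-carbomagnesiation of the propargylic alkoxide should place the heptenyl group on one alkyne carbon and magnesium on the other, cis to the chelating CH2O, so that carboxylation with retention and lactonization fix the tetrasubstituted C3=C4 geometry in a butenolide and differentiate the two hydroxymethyl groups.

Step 3
Reactants: 7 4-[(E)-hept-1-en-1-yl]-3-(hydroxymethyl)furan-2(5H)-one
Product: 8 3-{[(tert-butyldimethylsilyl)oxy]methyl}-4-[(E)-hept-1-en-1-yl]furan-2(5H)-one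
Conditions: TBSCl, imidazole, DMF, rt
Reagents that add atoms: tert-butyldimethylsilyl chloride, CC(C)(C)[Si](C)(C)Cl
Why: Silyl ether formation at the only free alcohol; the lactone is untouched.

Step 4
Reactants: 8 3-{[(tert-butyldimethylsilyl)oxy]methyl}-4-[(E)-hept-1-en-1-yl]furan-2(5H)-one
Product: 9 (2Z,4E)-2-{[(tert-butyldimethylsilyl)oxy]methyl}-3-(hydroxymethyl)-N-methoxy-N-methyldeca-2,4-dienamide
Conditions: MeNH(OMe)·HCl, i-PrMgCl, THF, −20 → 0 °C
Reagents that add atoms: N,O-dimethylhydroxylamine hydrochloride, CNOC.Cl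
Why: Aminolysis of the lactone by the chloromagnesium amide (Weinreb amide formation) should open the ring without touching the alkene geometry and free the future C2 carbon as a primary alcohol.

Step 5
Reactants: 9 (2Z,4E)-2-{[(tert-butyldimethylsilyl)oxy]methyl}-3-(hydroxymethyl)-N-methoxy-N-methyldeca-2,4-dienamide
Product: 10 (2Z,4E)-2-{[(tert-butyldimethylsilyl)oxy]methyl}-N-methoxy-N-methyl-3-{[(triethylsilyl)oxy]methyl}deca-2,4-dienamide
Conditions: TESCl, imidazole, CH2Cl2, 0 °C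
Reagents that add atoms: chlorotriethylsilane, CC[Si](Cl)(CC)CC
Why: Immediate silyl ether formation prevents relactonization; a primary triethylsilyl ether is chosen because it can later be oxidized directly.

Step 6
Reactants: 10 (2Z,4E)-2-{[(tert-butyldimethylsilyl)oxy]methyl}-N-methoxy-N-methyl-3-{[(triethylsilyl)oxy]methyl}deca-2,4-dienamide; 11 pent-1-en-4-yne
Product: 13 (7Z,9E)-7-{[(tert-butyldimethylsilyl)oxy]methyl}-8-{[(triethylsilyl)oxy]methyl}pentadeca-1,7,9-trien-4-yn-6-one, via pent-4-en-1-ynyllithium 12 (not isolated)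
Conditions: 11, n-BuLi, THF, −78 °C; then 10, −78 → −20 °C; aq. NH4Cl
Reagents that add atoms: none
Why: Weinreb ketone synthesis: the acetylide adds once through a stable chelated tetrahedral intermediate, and the fully substituted β-carbon blocks conjugate addition.

Step 7
Reactants: 13 (7Z,9E)-7-{[(tert-butyldimethylsilyl)oxy]methyl}-8-{[(triethylsilyl)oxy]methyl}pentadeca-1,7,9-trien-4-yn-6-one
Product: 14 (6S,7Z,9E)-7-{[(tert-butyldimethylsilyl)oxy]methyl}-8-{[(triethylsilyl)oxy]methyl}pentadeca-1,7,9-trien-4-yn-6-ol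
Conditions: (R)-2-methyl-CBS-oxazaborolidine (20 mol %), BH3·SMe2, THF, −30 °C; MeOH
Reagents that add atoms: none
Why: Corey–Bakshi–Shibata reduction with the alkynyl group as the small and the tetrasubstituted alkenyl group as the large substituent should set the carbinol as (S), which is C5 of the target (5R there only through a priority change).

Step 8
Reactants: 14 (6S,7Z,9E)-7-{[(tert-butyldimethylsilyl)oxy]methyl}-8-{[(triethylsilyl)oxy]methyl}pentadeca-1,7,9-trien-4-yn-6-ol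
Product: 16 (4Z,6S,7Z,9E)-7-{[(tert-butyldimethylsilyl)oxy]methyl}-4-iodo-8-{[(triethylsilyl)oxy]methyl}pentadeca-1,4,7,9-tetraen-6-ol, via cyclic alkenylalanate 15 (not isolated)
Conditions: NaAlH2(OCH2CH2OMe)2, THF, 0 °C → rt; then I2, −78 °C
Reagents that add atoms: iodine, II
Why: Hydroxyl-directed trans-hydroalumination of the propargylic alcohol puts aluminium on the distal carbon in a five-membered alanate, and iodinolysis with retention should give the (Z)-iodoalkene with iodine cis to the carbinol carbon, the geometry the ring closure needs.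

Step 9
Reactants: 16 (4Z,6S,7Z,9E)-7-{[(tert-butyldimethylsilyl)oxy]methyl}-4-iodo-8-{[(triethylsilyl)oxy]methyl}pentadeca-1,4,7,9-tetraen-6-ol
Product: 17 (4Z,6S,7Z,9E)-7-{[(tert-butyldimethylsilyl)oxy]methyl}-4-iodo-6-[(triethylsilyl)oxy]-8-{[(triethylsilyl)oxy]methyl}pentadeca-1,4,7,9-tetraene
Conditions: TESCl, imidazole, DMAP (cat.), CH2Cl2, rt
Reagents that add atoms: chlorotriethylsilane, CC[Si](Cl)(CC)CC
Why: Silyl ether formation masks the C5 hydroxyl, which would otherwise form a lactol (and then a furan) with the cis aldehyde made in step 12.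

Step 10
Reactants: 18 2-(trimethylsilyl)ethanol; 19 2-methylprop-2-enoyl chloride
Product: 20 2-(trimethylsilyl)ethyl 2-methylprop-2-enoate
Conditions: Et3N, DMAP (cat.), CH2Cl2, 0 °C
Reagents that add atoms: none
Why: Acylation of the alcohol by the acid chloride (esterification) gives a methacrylate whose ester can later be removed by fluoride.

Step 11
Reactants: 17 (4Z,6S,7Z,9E)-7-{[(tert-butyldimethylsilyl)oxy]methyl}-4-iodo-6-[(triethylsilyl)oxy]-8-{[(triethylsilyl)oxy]methyl}pentadeca-1,4,7,9-tetraene; 20 2-(trimethylsilyl)ethyl 2-methylprop-2-enoate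
Product: 21 2-(trimethylsilyl)ethyl (2E,5Z,7S,8Z,10E)-8-{[(tert-butyldimethylsilyl)oxy]methyl}-5-iodo-2-methyl-7-[(triethylsilyl)oxy]-9-{[(triethylsilyl)oxy]methyl}hexadeca-2,5,8,10-tetraenoate
Conditions: second-generation Hoveyda–Grubbs catalyst [RuCl2(H2IMes)(=CH-C6H4-2-OiPr)] (5 mol %), 20 (5 equiv), CH2Cl2, 40 °C
Reagents that add atoms: none
Why: Olefin cross-metathesis of the only monosubstituted alkene with excess methacrylate should give the (E)-trisubstituted enoate, the tetrasubstituted alkene, the hindered conjugated internal alkene and the iodoalkene being poor metathesis partners.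

Step 12
Reactants: 21 2-(trimethylsilyl)ethyl (2E,5Z,7S,8Z,10E)-8-{[(tert-butyldimethylsilyl)oxy]methyl}-5-iodo-2-methyl-7-[(triethylsilyl)oxy]-9-{[(triethylsilyl)oxy]methyl}hexadeca-2,5,8,10-tetraenoate
Product: 22 2-(trimethylsilyl)ethyl (2E,5Z,7S,8Z,10E)-8-{[(tert-butyldimethylsilyl)oxy]methyl}-9-formyl-5-iodo-2-methyl-7-[(triethylsilyl)oxy]hexadeca-2,5,8,10-tetraenoate
Conditions: (COCl)2, DMSO, CH2Cl2, −78 → −40 °C; Et3N, → 0 °C
Reagents that add atoms: none
Why: Under Swern conditions a primary triethylsilyl ether is cleaved and oxidized directly to the aldehyde while the secondary triethylsilyl ether and the tert-butyldimethylsilyl ether persist.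

Step 13
Reactants: 22 2-(trimethylsilyl)ethyl (2E,5Z,7S,8Z,10E)-8-{[(tert-butyldimethylsilyl)oxy]methyl}-9-formyl-5-iodo-2-methyl-7-[(triethylsilyl)oxy]hexadeca-2,5,8,10-tetraenoate
Product: 24 2-(trimethylsilyl)ethyl (2E)-4-[(3S,6S)-4-{[(tert-butyldimethylsilyl)oxy]methyl}-5-[(E)-hept-1-en-1-yl]-6-hydroxy-3-[(triethylsilyl)oxy]cyclohexa-1,4-dien-1-yl]-2-methylbut-2-enoate, via alkenylchromium dichloride 23 (not isolated)
Conditions: CrCl2 (8 equiv), NiCl2 (2 mol %), degassed DMSO, rt, 0.005 M; aq. sodium potassium tartrate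
Reagents that add atoms: none
Why: Zerovalent nickel, formed from NiCl2 by CrCl2, inserts into the C–I bond with retention and passes the (Z)-alkenyl group to trivalent chromium; the alkenylchromium 23 then adds to the aldehyde carbon and forms the C1–C2 bond. The closest known reaction type is the intramolecular Nozaki–Hiyama–Kishi alkenylation of aldehydes used to close six-membered and larger carbocycles. The ring closes in a 6-exo-trig mode, and the two (Z)-alkenes of the chain hold the reacting carbons on the same side, so cyclization should outrun intermolecular coupling. The new C2 stereocentre is controlled by the C5 triethylsilyloxy group across the forming, boat-like 1,4-diene ring: the chromium-bound carbonyl oxygen should avoid the face carrying the silyloxy group, giving the 1,4-trans dienol. The step needs chemoselectivity for the aldehyde over the ester and for the iodoalkene over the other alkenes, which the reagent provides, and survival of an acid-labile doubly allylic carbinol, which the neutral medium and work-up provide.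

Step 14
Reactants: 24 2-(trimethylsilyl)ethyl (2E)-4-[(3S,6S)-4-{[(tert-butyldimethylsilyl)oxy]methyl}-5-[(E)-hept-1-en-1-yl]-6-hydroxy-3-[(triethylsilyl)oxy]cyclohexa-1,4-dien-1-yl]-2-methylbut-2-enoate
Product: 25 2-(trimethylsilyl)ethyl (2E)-4-[(3S,6S)-6-[(tert-butyldimethylsilyl)oxy]-4-{[(tert-butyldimethylsilyl)oxy]methyl}-5-[(E)-hept-1-en-1-yl]-3-[(triethylsilyl)oxy]cyclohexa-1,4-dien-1-yl]-2-methylbut-2-enoate
Conditions: TBSOTf, 2,6-lutidine (excess), CH2Cl2, −78 °C
Reagents that add atoms: tert-butyldimethylsilyl trifluoromethanesulfonate, CC(C)(C)[Si](C)(C)OS(=O)(=O)C(F)(F)F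
Why: Silyl ether formation with the silyl triflate at low temperature and excess base protects the hindered doubly allylic C2 alcohol without ionizing it.

Step 15
Reactants: 25 2-(trimethylsilyl)ethyl (2E)-4-[(3S,6S)-6-[(tert-butyldimethylsilyl)oxy]-4-{[(tert-butyldimethylsilyl)oxy]methyl}-5-[(E)-hept-1-en-1-yl]-3-[(triethylsilyl)oxy]cyclohexa-1,4-dien-1-yl]-2-methylbut-2-enoate
Product: 26 2-(trimethylsilyl)ethyl (2E)-4-[(3S,6S)-6-[(tert-butyldimethylsilyl)oxy]-4-{[(tert-butyldimethylsilyl)oxy]methyl}-5-[(E)-hept-1-en-1-yl]-3-hydroxycyclohexa-1,4-dien-1-yl]-2-methylbut-2-enoate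
Conditions: HF·pyridine, pyridine (excess), THF, 0 °C
Reagents that add atoms: none
Why: Selective desilylation: buffered HF·pyridine cleaves a secondary triethylsilyl ether much faster than the tert-butyldimethylsilyl ethers, so only the C5 hydroxyl should be freed.

Step 16
Reactants: 26 2-(trimethylsilyl)ethyl (2E)-4-[(3S,6S)-6-[(tert-butyldimethylsilyl)oxy]-4-{[(tert-butyldimethylsilyl)oxy]methyl}-5-[(E)-hept-1-en-1-yl]-3-hydroxycyclohexa-1,4-dien-1-yl]-2-methylbut-2-enoate
Product: 27 2-(trimethylsilyl)ethyl (2E)-4-[(1R,2R,5R,6R)-2-[(tert-butyldimethylsilyl)oxy]-4-{[(tert-butyldimethylsilyl)oxy]methyl}-3-[(E)-hept-1-en-1-yl]-5-hydroxy-7-oxabicyclo[4.1.0]hept-3-en-1-yl]-2-methylbut-2-enoate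
Conditions: VO(acac)2 (5 mol %), t-BuOOH (decane), CH2Cl2, 0 °C
Reagents that add atoms: tert-butyl hydroperoxide, CC(C)(C)OO
Why: Vanadium-catalysed hydroxyl-directed epoxidation: the vanadate ester of the C5 alcohol should deliver oxygen to the cis face of the C6=C1 alkene while the C2 silyl ether shields the other face, which sets C1 and C6 with the epoxide cis to C5–OH and trans to C2–O; preference over the C3=C4 alkene rests only on the bulky silyloxymethyl group at C4 and the three allylic C–O bonds on that alkene.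

Step 17
Reactants: 27 2-(trimethylsilyl)ethyl (2E)-4-[(1R,2R,5R,6R)-2-[(tert-butyldimethylsilyl)oxy]-4-{[(tert-butyldimethylsilyl)oxy]methyl}-3-[(E)-hept-1-en-1-yl]-5-hydroxy-7-oxabicyclo[4.1.0]hept-3-en-1-yl]-2-methylbut-2-enoate
Product: 28 (2E)-4-[(1S,2R,5R,6R)-3-[(E)-hept-1-en-1-yl]-2,5-dihydroxy-4-(hydroxymethyl)-7-oxabicyclo[4.1.0]hept-3-en-1-yl]-2-methylbut-2-enoic acid
Conditions: Bu4NF, THF, 0 °C → rt; aq. NH4Cl
Reagents that add atoms: none
Why: Global deprotection: fluoride cleaves both silyl ethers and removes the 2-(trimethylsilyl)ethyl ester by β-elimination, avoiding the aqueous base that could trigger epoxide migration.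

**Compound list**

1 | hept-1-yne | C#CCCCCC | starting material
2 | chlorobis(cyclopentadienyl)[(E)-hept-1-en-1-yl]zirconium | CCCCC/C=C/[Zr](Cl)(C1C=CC=C1)C1C=CC=C1 | intermediate
3 | (E)-1-iodohept-1-ene | CCCCC/C=C/I | intermediate
4 | but-2-yne-1,4-diol | OCC#CCO | starting material
5 | (E)-hept-1-en-1-ylmagnesium chloride | CCCCC/C=C/[Mg]Cl | intermediate
6 | alkenylmagnesium chelate: (Z)-2-(chloromagnesio)-3-[(E)-hept-1-en-1-yl]but-2-ene-1,4-diol bis(chloromagnesium alkoxide) | CCCCC/C=C/C(CO[Mg]Cl)=C(\CO[Mg]Cl)[Mg]Cl | intermediate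
7 | 4-[(E)-hept-1-en-1-yl]-3-(hydroxymethyl)furan-2(5H)-one | CCCCC/C=C/C1=C(CO)C(=O)OC1 | intermediate
8 | 3-{[(tert-butyldimethylsilyl)oxy]methyl}-4-[(E)-hept-1-en-1-yl]furan-2(5H)-one | CCCCC/C=C/C1=C(CO[Si](C)(C)C(C)(C)C)C(=O)OC1 | intermediate
9 | (2Z,4E)-2-{[(tert-butyldimethylsilyl)oxy]methyl}-3-(hydroxymethyl)-N-methoxy-N-methyldeca-2,4-dienamide | CCCCC/C=C/C(CO)=C(\CO[Si](C)(C)C(C)(C)C)C(=O)N(C)OC | intermediate
10 | (2Z,4E)-2-{[(tert-butyldimethylsilyl)oxy]methyl}-N-methoxy-N-methyl-3-{[(triethylsilyl)oxy]methyl}deca-2,4-dienamide | CCCCC/C=C/C(CO[Si](CC)(CC)CC)=C(\CO[Si](C)(C)C(C)(C)C)C(=O)N(C)OC | intermediate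
11 | pent-1-en-4-yne | C=CCC#C | starting material
12 | pent-4-en-1-yn-1-yllithium | [Li]C#CCC=C | intermediate
13 | (7Z,9E)-7-{[(tert-butyldimethylsilyl)oxy]methyl}-8-{[(triethylsilyl)oxy]methyl}pentadeca-1,7,9-trien-4-yn-6-one | CCCCC/C=C/C(CO[Si](CC)(CC)CC)=C(\CO[Si](C)(C)C(C)(C)C)C(=O)C#CCC=C | intermediate
14 | (6S,7Z,9E)-7-{[(tert-butyldimethylsilyl)oxy]methyl}-8-{[(triethylsilyl)oxy]methyl}pentadeca-1,7,9-trien-4-yn-6-ol | CCCCC/C=C/C(CO[Si](CC)(CC)CC)=C(\CO[Si](C)(C)C(C)(C)C)[C@@H](O)C#CCC=C | intermediate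
15 | cyclic sodium alkenylalanate of 14 (five-membered O–Al–C=C–C ring, aluminium on the former C4, two 2-methoxyethoxy groups on aluminium) | [Na+].CCCCC/C=C/C(CO[Si](CC)(CC)CC)=C(\CO[Si](C)(C)C(C)(C)C)[C@H]1O[Al-](OCCOC)(OCCOC)C(CC=C)=C1 | intermediate
16 | (4Z,6S,7Z,9E)-7-{[(tert-butyldimethylsilyl)oxy]methyl}-4-iodo-8-{[(triethylsilyl)oxy]methyl}pentadeca-1,4,7,9-tetraen-6-ol | CCCCC/C=C/C(CO[Si](CC)(CC)CC)=C(\CO[Si](C)(C)C(C)(C)C)[C@@H](O)/C=C(\I)CC=C | intermediate
17 | (4Z,6S,7Z,9E)-7-{[(tert-butyldimethylsilyl)oxy]methyl}-4-iodo-6-[(triethylsilyl)oxy]-8-{[(triethylsilyl)oxy]methyl}pentadeca-1,4,7,9-tetraene | CCCCC/C=C/C(CO[Si](CC)(CC)CC)=C(\CO[Si](C)(C)C(C)(C)C)[C@@H](O[Si](CC)(CC)CC)/C=C(\I)CC=C | intermediate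
18 | 2-(trimethylsilyl)ethanol | C[Si](C)(C)CCO | starting material
19 | 2-methylprop-2-enoyl chloride | CC(=C)C(Cl)=O | starting material
20 | 2-(trimethylsilyl)ethyl 2-methylprop-2-enoate | CC(=C)C(=O)OCC[Si](C)(C)C | intermediate
21 | 2-(trimethylsilyl)ethyl (2E,5Z,7S,8Z,10E)-8-{[(tert-butyldimethylsilyl)oxy]methyl}-5-iodo-2-methyl-7-[(triethylsilyl)oxy]-9-{[(triethylsilyl)oxy]methyl}hexadeca-2,5,8,10-tetraenoate | CCCCC/C=C/C(CO[Si](CC)(CC)CC)=C(\CO[Si](C)(C)C(C)(C)C)[C@@H](O[Si](CC)(CC)CC)/C=C(\I)C/C=C(\C)C(=O)OCC[Si](C)(C)C | intermediate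
22 | 2-(trimethylsilyl)ethyl (2E,5Z,7S,8Z,10E)-8-{[(tert-butyldimethylsilyl)oxy]methyl}-9-formyl-5-iodo-2-methyl-7-[(triethylsilyl)oxy]hexadeca-2,5,8,10-tetraenoate | CCCCC/C=C/C(C=O)=C(\CO[Si](C)(C)C(C)(C)C)[C@@H](O[Si](CC)(CC)CC)/C=C(\I)C/C=C(\C)C(=O)OCC[Si](C)(C)C | intermediate
23 | alkenylchromium dichloride from 22 (CrCl2 in place of iodine at C5, geometry retained) | CCCCC/C=C/C(C=O)=C(\CO[Si](C)(C)C(C)(C)C)[C@@H](O[Si](CC)(CC)CC)/C=C(\[Cr](Cl)Cl)C/C=C(\C)C(=O)OCC[Si](C)(C)C | intermediate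
24 | 2-(trimethylsilyl)ethyl (2E)-4-[(3S,6S)-4-{[(tert-butyldimethylsilyl)oxy]methyl}-5-[(E)-hept-1-en-1-yl]-6-hydroxy-3-[(triethylsilyl)oxy]cyclohexa-1,4-dien-1-yl]-2-methylbut-2-enoate (3-O and 6-O trans) | CCCCC/C=C/C1=C(CO[Si](C)(C)C(C)(C)C)[C@@H](O[Si](CC)(CC)CC)C=C(C/C=C(\C)C(=O)OCC[Si](C)(C)C)[C@@H]1O | intermediate
25 | 2-(trimethylsilyl)ethyl (2E)-4-[(3S,6S)-6-[(tert-butyldimethylsilyl)oxy]-4-{[(tert-butyldimethylsilyl)oxy]methyl}-5-[(E)-hept-1-en-1-yl]-3-[(triethylsilyl)oxy]cyclohexa-1,4-dien-1-yl]-2-methylbut-2-enoate | CCCCC/C=C/C1=C(CO[Si](C)(C)C(C)(C)C)[C@@H](O[Si](CC)(CC)CC)C=C(C/C=C(\C)C(=O)OCC[Si](C)(C)C)[C@@H]1O[Si](C)(C)C(C)(C)C | intermediate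
26 | 2-(trimethylsilyl)ethyl (2E)-4-[(3S,6S)-6-[(tert-butyldimethylsilyl)oxy]-4-{[(tert-butyldimethylsilyl)oxy]methyl}-5-[(E)-hept-1-en-1-yl]-3-hydroxycyclohexa-1,4-dien-1-yl]-2-methylbut-2-enoate | CCCCC/C=C/C1=C(CO[Si](C)(C)C(C)(C)C)[C@@H](O)C=C(C/C=C(\C)C(=O)OCC[Si](C)(C)C)[C@@H]1O[Si](C)(C)C(C)(C)C | intermediate
27 | 2-(trimethylsilyl)ethyl (2E)-4-[(1R,2R,5R,6R)-2-[(tert-butyldimethylsilyl)oxy]-4-{[(tert-butyldimethylsilyl)oxy]methyl}-3-[(E)-hept-1-en-1-yl]-5-hydroxy-7-oxabicyclo[4.1.0]hept-3-en-1-yl]-2-methylbut-2-enoate | CCCCC/C=C/C1=C(CO[Si](C)(C)C(C)(C)C)[C@@H](O)[C@H]2O[C@@]2(C/C=C(\C)C(=O)OCC[Si](C)(C)C)[C@@H]1O[Si](C)(C)C(C)(C)C | intermediate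
28 | (2E)-4-[(1S,2R,5R,6R)-3-[(E)-hept-1-en-1-yl]-2,5-dihydroxy-4-(hydroxymethyl)-7-oxabicyclo[4.1.0]hept-3-en-1-yl]-2-methylbut-2-enoic acid | CCCCC/C=C/C1=C(CO)[C@@H](O)[C@H]2O[C@@]2(C/C=C(\C)C(=O)O)[C@@H]1O | target

**Step count.** Total: 17 steps. Longest linear sequence: 16 steps (steps 1–9 and 11–17; step 10 is a one-step side branch).

**Steps most likely to fail**

1. Step 13 (ring closure). The facial bias must be transmitted over a 1,4-distance, so the aldehyde may be attacked from both faces. The doubly allylic dienol can also lose its oxygen functions and aromatize on acidic contact. Fallback, setting out from 22: if the closure gives mainly the 1,4-cis dienol F1 (the C2 epimer of 24), the C2 centre is not kept but re-made. Epoxidation of F1 with VO(acac)2 and t-BuOOH is then directed by its own free C2 hydroxyl, which lies on the same face as the C5 silyloxy group, and should give the all-cis epoxy alcohol F2 with the epoxide on the correct face. Dess–Martin oxidation gives the epoxy enone F3, which can no longer aromatize. NaBH4/CeCl3 reduction, with hydride approaching anti to the C1 side chain on the quaternary epoxide carbon, should give the trans epoxy alcohol F4. Bu4NF then removes the triethylsilyl, tert-butyldimethylsilyl and silylethyl groups and the route is rejoined at 28.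

2. Step 16 (directed epoxidation). The C3=C4 alkene is also allylic to the C5 hydroxyl and electronically similar to C6=C1, so competing epoxidation there is possible. Vanadium may also oxidize the doubly allylic alcohol to a dienone that aromatizes. Fallback, setting out from 25: longer exposure to HF·pyridine removes the triethylsilyl ether and the primary tert-butyldimethylsilyl ether to give the diol F5. TEMPO with PhI(OAc)2 oxidizes only the primary allylic alcohol to the enal F6, which makes C3=C4 electron-poor and unreactive toward the vanadium peroxide. The same VO(acac)2 epoxidation then gives the epoxy enal F7, and NaBH4/CeCl3 at −78 °C restores the hydroxymethyl group in F8. Bu4NF completes the deprotection and the route is rejoined at 28.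

3. Step 2 (carbomagnesiation and carboxylation). The alkenyl Grignard may be protonated by incompletely deprotonated diol, a copper-mediated syn pathway may erode the anti-addition, and the hindered alkenylmagnesium may be carboxylated inefficiently. Fallback, setting out from 1: hydroboration with pinacolborane (Cp2Zr(H)Cl cat.) gives the (E)-alkenylboronate F9. Suzuki–Miyaura coupling (Pd(PPh3)4, CsF) with commercial 3,4-dibromofuran-2(5H)-one should occur at the more reactive C4 bromide and give the bromobutenolide F10. Stille coupling with (tributylstannyl)methanol (Pd(PPh3)4) installs the hydroxymethyl group and the route is rejoined at 7.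

**Further compounds**

F1 | step 13 | 2-(trimethylsilyl)ethyl (2E)-4-[(3S,6R)-4-{[(tert-butyldimethylsilyl)oxy]methyl}-5-[(E)-hept-1-en-1-yl]-6-hydroxy-3-[(triethylsilyl)oxy]cyclohexa-1,4-dien-1-yl]-2-methylbut-2-enoate (1,4-cis dienol) | CCCCC/C=C/C1=C(CO[Si](C)(C)C(C)(C)C)[C@@H](O[Si](CC)(CC)CC)C=C(C/C=C(\C)C(=O)OCC[Si](C)(C)C)[C@H]1O
F2 | step 13 | 2-(trimethylsilyl)ethyl (2E)-4-[(1S,2S,5R,6R)-4-{[(tert-butyldimethylsilyl)oxy]methyl}-3-[(E)-hept-1-en-1-yl]-2-hydroxy-5-[(triethylsilyl)oxy]-7-oxabicyclo[4.1.0]hept-3-en-1-yl]-2-methylbut-2-enoate | CCCCC/C=C/C1=C(CO[Si](C)(C)C(C)(C)C)[C@@H](O[Si](CC)(CC)CC)[C@H]2O[C@@]2(C/C=C(\C)C(=O)OCC[Si](C)(C)C)[C@H]1O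
F3 | step 13 | 2-(trimethylsilyl)ethyl (2E)-4-[(1R,5R,6R)-4-{[(tert-butyldimethylsilyl)oxy]methyl}-3-[(E)-hept-1-en-1-yl]-2-oxo-5-[(triethylsilyl)oxy]-7-oxabicyclo[4.1.0]hept-3-en-1-yl]-2-methylbut-2-enoate | CCCCC/C=C/C1=C(CO[Si](C)(C)C(C)(C)C)[C@@H](O[Si](CC)(CC)CC)[C@H]2O[C@@]2(C/C=C(\C)C(=O)OCC[Si](C)(C)C)C1=O
F4 | step 13 | 2-(trimethylsilyl)ethyl (2E)-4-[(1S,2R,5R,6R)-4-{[(tert-butyldimethylsilyl)oxy]methyl}-3-[(E)-hept-1-en-1-yl]-2-hydroxy-5-[(triethylsilyl)oxy]-7-oxabicyclo[4.1.0]hept-3-en-1-yl]-2-methylbut-2-enoate | CCCCC/C=C/C1=C(CO[Si](C)(C)C(C)(C)C)[C@@H](O[Si](CC)(CC)CC)[C@H]2O[C@@]2(C/C=C(\C)C(=O)OCC[Si](C)(C)C)[C@@H]1O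
F5 | step 16 | 2-(trimethylsilyl)ethyl (2E)-4-[(3S,6S)-6-[(tert-butyldimethylsilyl)oxy]-5-[(E)-hept-1-en-1-yl]-3-hydroxy-4-(hydroxymethyl)cyclohexa-1,4-dien-1-yl]-2-methylbut-2-enoate | CCCCC/C=C/C1=C(CO)[C@@H](O)C=C(C/C=C(\C)C(=O)OCC[Si](C)(C)C)[C@@H]1O[Si](C)(C)C(C)(C)C
F6 | step 16 | 2-(trimethylsilyl)ethyl (2E)-4-[(3S,6S)-6-[(tert-butyldimethylsilyl)oxy]-4-formyl-5-[(E)-hept-1-en-1-yl]-3-hydroxycyclohexa-1,4-dien-1-yl]-2-methylbut-2-enoate | CCCCC/C=C/C1=C(C=O)[C@@H](O)C=C(C/C=C(\C)C(=O)OCC[Si](C)(C)C)[C@@H]1O[Si](C)(C)C(C)(C)C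
F7 | step 16 | 2-(trimethylsilyl)ethyl (2E)-4-[(1R,2R,5R,6R)-2-[(tert-butyldimethylsilyl)oxy]-4-formyl-3-[(E)-hept-1-en-1-yl]-5-hydroxy-7-oxabicyclo[4.1.0]hept-3-en-1-yl]-2-methylbut-2-enoate | CCCCC/C=C/C1=C(C=O)[C@@H](O)[C@H]2O[C@@]2(C/C=C(\C)C(=O)OCC[Si](C)(C)C)[C@@H]1O[Si](C)(C)C(C)(C)C
F8 | step 16 | 2-(trimethylsilyl)ethyl (2E)-4-[(1R,2R,5R,6R)-2-[(tert-butyldimethylsilyl)oxy]-3-[(E)-hept-1-en-1-yl]-5-hydroxy-4-(hydroxymethyl)-7-oxabicyclo[4.1.0]hept-3-en-1-yl]-2-methylbut-2-enoate | CCCCC/C=C/C1=C(CO)[C@@H](O)[C@H]2O[C@@]2(C/C=C(\C)C(=O)OCC[Si](C)(C)C)[C@@H]1O[Si](C)(C)C(C)(C)C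
F9 | step 2 | 2-[(E)-hept-1-en-1-yl]-4,4,5,5-tetramethyl-1,3,2-dioxaborolane | CCCCC/C=C/B1OC(C)(C)C(C)(C)O1
F10 | step 2 | 3-bromo-4-[(E)-hept-1-en-1-yl]furan-2(5H)-one | CCCCC/C=C/C1=C(Br)C(=O)OC1
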